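## Retrosynthetic overview

- Target ⇐ buffered fluoride cleavage of two aryl TIPS ethers; the CO2H group ⇐ nitrosative Nef oxidation of the CH2NO2 group of an anti γ-nitro methyl ester.
- anti γ-Nitro ester (C2–C3 bond, both stereocentres, methyl ester already in place) ⇐ carbene-catalysed oxidative azolium-enolate/nitroalkene [4+2] addition, then methanolysis. This is the only asymmetric step and it is metal-free.
- Enolate precursor (a 3-arylpropanal) ⇐ Heck arylation of allyl alcohol at the C–I bond of 2-bromo-5-iodophenol, Stille prenylation at C–Br, O-silylation. Heterodiene ⇐ O-silylation of 4-[(E)-2-nitroethenyl]phenol.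
- Rings: both benzene rings are bought. The only ring formed is a transient six-membered cyclic acyl nitronate in the key step, opened in the same flask.

Assumption: the starting materials and reagents named are taken as catalogue items, and the triazolium enantiomer in step 5 is assigned by analogy with enone annulations; its antipode would be used if the first run gave the enantiomeric ester.

## Route

Step 1
Reactants: 1 2-bromo-5-iodophenol; 2 prop-2-en-1-ol (allyl alcohol)
Product: 3 3-(4-bromo-3-hydroxyphenyl)propanal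
Conditions: Pd(OAc)2 (3 mol%), n-Bu4NCl, NaHCO3, DMF, 45 °C
Reagents that add atoms: none
Why: Jeffery-type Heck reaction in which oxidative addition occurs only at the C–I bond at this temperature, and insertion of allyl alcohol followed by β-hydride elimination toward the carbinol carbon gives an enol that tautomerises to the aldehyde, leaving C–Br for step 2.

Step 2
Reactants: 3 3-(4-bromo-3-hydroxyphenyl)propanal
Product: 4 3-[3-hydroxy-4-(3-methylbut-2-en-1-yl)phenyl]propanal
Conditions: Bu3SnCH2CH=CMe2 (1.3 equiv), Pd(PPh3)4 (5 mol%), DMF, 95 °C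
Reagents that add atoms: tributyl(3-methylbut-2-en-1-yl)stannane, CCCC[Sn](CCCC)(CCCC)CC=C(C)C
Why: Stille cross-coupling at the remaining C–Br bond runs under neutral conditions that tolerate the enolisable aldehyde and the free phenol, and the allylstannane transfers its unsubstituted terminus to give the linear prenyl group.

Step 3
Reactants: 4 3-[3-hydroxy-4-(3-methylbut-2-en-1-yl)phenyl]propanal
Product: 5 3-[4-(3-methylbut-2-en-1-yl)-3-(triisopropylsilyloxy)phenyl]propanal
Conditions: TIPSCl (1.2 equiv), imidazole (2.5 equiv), DMF, rt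
Reagents that add atoms: chlorotriisopropylsilane, CC(C)[Si](Cl)(C(C)C)C(C)C
Why: Imidazole-promoted O-silylation masks the phenol, which would otherwise be acylated in step 5 and C-nitrosated in step 6, and the bulky TIPS ether survives carbonate base, methanol and acetic acid.

Step 4
Reactants: 6 4-[(E)-2-nitroethenyl]phenol
Product: 7 triisopropyl{4-[(E)-2-nitroethenyl]phenoxy}silane
Conditions: TIPSCl (1.1 equiv), imidazole (2.2 equiv), CH2Cl2, 0 °C to rt
Reagents that add atoms: chlorotriisopropylsilane, CC(C)[Si](Cl)(C(C)C)C(C)C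
Why: O-silylation of the acidic vinylogous phenol keeps the nitroalkene neutral and electrophilic under the basic conditions of step 5.

Step 5
Reactants: 5 3-[4-(3-methylbut-2-en-1-yl)-3-(triisopropylsilyloxy)phenyl]propanal (1.3 equiv); 7 triisopropyl{4-[(E)-2-nitroethenyl]phenoxy}silane (1.0 equiv)
Product: 9 methyl (2R,3R)-2-{[4-(3-methylbut-2-en-1-yl)-3-(triisopropylsilyloxy)phenyl]methyl}-4-nitro-3-[4-(triisopropylsilyloxy)phenyl]butanoate, via cyclic acyl nitronate 8 (not isolated)
Conditions: (5aS,10bR)-2-mesityl-5a,10b-dihydro-4H,6H-indeno[2,1-b][1,2,4]triazolo[4,3-d][1,4]oxazin-2-ium chloride (10 mol%), 3,3',5,5'-tetra-tert-butyl-4,4'-diphenoquinone (1.3 equiv), K2CO3, 4 Å MS, toluene, 0 °C to rt; then MeOH, 0 °C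
Reagents that add atoms: methanol, CO
Why: Proposed new method: the carbene adds to aldehyde 5, the Breslow intermediate is oxidised by the diphenoquinone to an acyl azolium, and α-deprotonation gives a (Z)-azolium enolate that meets nitroalkene 7 as a 4π heterodiene (O=N–C=C) in an endo, inverse-demand hetero-Diels–Alder-type addition with the bulky azolium exo, so that C–C bond formation and O-acylation of the nitronate give the cis-4,5-disubstituted cyclic acyl nitronate 8 (cis in the ring corresponds to anti in the open chain) and release the carbene; the catalyst enantiomer is the one that leaves the Si face of the enolate α-carbon open to the Re face of the nitroalkene, which sets 2R and 3R in one event, and methanol then opens the mixed anhydride to ester 9; the closest known reaction type is the carbene-catalysed oxidative azolium-enolate [4+2] annulation of simple aliphatic aldehydes with enones, which gives cis-3,4-disubstituted dihydropyranones, here transferred to a nitroalkene heterodiene with alcoholytic release of an open-chain γ-nitro ester.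

Step 6
Reactants: 9 methyl (2R,3R)-2-{[4-(3-methylbut-2-en-1-yl)-3-(triisopropylsilyloxy)phenyl]methyl}-4-nitro-3-[4-(triisopropylsilyloxy)phenyl]butanoate
Product: 10 (2R,3R)-4-methoxy-3-{[4-(3-methylbut-2-en-1-yl)-3-(triisopropylsilyloxy)phenyl]methyl}-4-oxo-2-[4-(triisopropylsilyloxy)phenyl]butanoic acid
Conditions: NaNO2 (3 equiv), AcOH (10 equiv), DMSO, 35 °C; aqueous work-up
Reagents that add atoms: sodium nitrite, [Na+].[O-]N=O; water, O
Why: Nitrosative Nef oxidation converts the primary nitro group through the nitrolic acid and nitrile oxide into the carboxylic acid without passing through an enolisable aldehyde, so the adjacent benzylic stereocentre is kept and the methyl ester is untouched.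

Step 7
Reactants: 10 (2R,3R)-4-methoxy-3-{[4-(3-methylbut-2-en-1-yl)-3-(triisopropylsilyloxy)phenyl]methyl}-4-oxo-2-[4-(triisopropylsilyloxy)phenyl]butanoic acid
Product: 11 (2R,3R)-3-{[3-hydroxy-4-(3-methylbut-2-en-1-yl)phenyl]methyl}-2-(4-hydroxyphenyl)-4-methoxy-4-oxobutanoic acid (CNP0437978.2)
Conditions: TBAF (2.5 equiv), AcOH (2.5 equiv), THF, 0 °C
Reagents that add atoms: none
Why: Fluoride cleaves both aryl silyl ethers, and the acetic acid buffer protects the methyl ester, the two α-stereocentres and the acid-sensitive ortho-prenylphenol.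

## Compound list

1 | 2-bromo-5-iodophenol | Oc1cc(I)ccc1Br | starting material
2 | prop-2-en-1-ol | C=CCO | starting material
3 | 3-(4-bromo-3-hydroxyphenyl)propanal | O=CCCc1ccc(Br)c(O)c1 | intermediate
4 | 3-[3-hydroxy-4-(3-methylbut-2-en-1-yl)phenyl]propanal | O=CCCc1ccc(CC=C(C)C)c(O)c1 | intermediate
5 | 3-[4-(3-methylbut-2-en-1-yl)-3-(triisopropylsilyloxy)phenyl]propanal | O=CCCc1ccc(CC=C(C)C)c(O[Si](C(C)C)(C(C)C)C(C)C)c1 | intermediate
6 | 4-[(E)-2-nitroethenyl]phenol | Oc1ccc(/C=C/[N+](=O)[O-])cc1 | starting material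
7 | triisopropyl{4-[(E)-2-nitroethenyl]phenoxy}silane | CC(C)[Si](Oc1ccc(/C=C/[N+](=O)[O-])cc1)(C(C)C)C(C)C | intermediate
8 | (4R,5R)-5-{[4-(3-methylbut-2-en-1-yl)-3-(triisopropylsilyloxy)phenyl]methyl}-4-[4-(triisopropylsilyloxy)phenyl]-4,5-dihydro-6H-1,2-oxazin-6-one 2-oxide | O=C1O[N+]([O-])=C[C@@H](c2ccc(O[Si](C(C)C)(C(C)C)C(C)C)cc2)[C@H]1Cc1ccc(CC=C(C)C)c(O[Si](C(C)C)(C(C)C)C(C)C)c1 | intermediate
9 | methyl (2R,3R)-2-{[4-(3-methylbut-2-en-1-yl)-3-(triisopropylsilyloxy)phenyl]methyl}-4-nitro-3-[4-(triisopropylsilyloxy)phenyl]butanoate | COC(=O)[C@H](Cc1ccc(CC=C(C)C)c(O[Si](C(C)C)(C(C)C)C(C)C)c1)[C@@H](C[N+](=O)[O-])c1ccc(O[Si](C(C)C)(C(C)C)C(C)C)cc1 | intermediate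
10 | (2R,3R)-4-methoxy-3-{[4-(3-methylbut-2-en-1-yl)-3-(triisopropylsilyloxy)phenyl]methyl}-4-oxo-2-[4-(triisopropylsilyloxy)phenyl]butanoic acid | COC(=O)[C@H](Cc1ccc(CC=C(C)C)c(O[Si](C(C)C)(C(C)C)C(C)C)c1)[C@@H](C(=O)O)c1ccc(O[Si](C(C)C)(C(C)C)C(C)C)cc1 | intermediate
11 | (2R,3R)-3-{[3-hydroxy-4-(3-methylbut-2-en-1-yl)phenyl]methyl}-2-(4-hydroxyphenyl)-4-methoxy-4-oxobutanoic acid | COC(=O)[C@H](Cc1ccc(CC=C(C)C)c(O)c1)[C@@H](C(=O)O)c1ccc(O)cc1 | target

## Step count and risks

Total step count: 7. Longest linear sequence: 6 (steps 1, 2, 3, 5, 6, 7).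

**Step 5 (the proposed new step).** The likely failures are Stetter-type addition of the Breslow intermediate to the nitroalkene, a second oxidation of the enolate to a cinnamoyl azolium, base-induced collapse of the acyl nitronate to a nitrile oxide before methanol is added, and a stepwise addition that erodes the cis (anti) selectivity. The fallback uses known enamine catalysis and sets out from 5 and 7. An anti-selective tripeptide amine catalyst of the proline-N-terminus, carboxylic-acid-side-chain class (5 mol%, CHCl3/i-PrOH, rt) gives (2R,3R)-2-{[4-(3-methylbut-2-en-1-yl)-3-(triisopropylsilyloxy)phenyl]methyl}-4-nitro-3-[4-(triisopropylsilyloxy)phenyl]butanal F2. Pinnick oxidation (NaClO2, NaH2PO4, excess 2-methyl-2-butene, t-BuOH/H2O) gives the corresponding (2R,3R)-4-nitrobutanoic acid F3. Methylation with TMSCHN2 in MeOH/toluene at 0 °C comes back to the route at 9.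

**Step 6 (Nef oxidation).** The nitrosating medium may attack the trisubstituted prenyl alkene, and any silyl loss would expose a phenol to C-nitrosation. The fallback moves the prenylation behind the Nef step and sets out from 3. Silylation as in step 3 gives 3-[4-bromo-3-(triisopropylsilyloxy)phenyl]propanal F4. The conditions of step 5 with 7 give, through the bromo cyclic acyl nitronate F5, methyl (2R,3R)-2-{[4-bromo-3-(triisopropylsilyloxy)phenyl]methyl}-4-nitro-3-[4-(triisopropylsilyloxy)phenyl]butanoate F6. The conditions of step 6, now with no alkene present, give the bromo acid (2R,3R)-3-{[4-bromo-3-(triisopropylsilyloxy)phenyl]methyl}-4-methoxy-4-oxo-2-[4-(triisopropylsilyloxy)phenyl]butanoic acid F7. Suzuki–Miyaura coupling of F7 with 3-methylbut-2-en-1-ylboronic acid pinacol ester (Pd(OAc)2 with a bulky biarylphosphine under linear-selective conditions, K3PO4, THF/H2O, 40 °C) comes back to the route at 10.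

**Step 2 (Stille prenylation).** The allylstannane may couple in part through its substituted terminus, giving the reverse-prenyl isomer, or be lost by protodestannylation. The fallback sets out from 3. Stille coupling with allyltributylstannane (Pd(PPh3)4, DMF, 95 °C) has no regiochemical ambiguity and gives 3-[3-hydroxy-4-(prop-2-en-1-yl)phenyl]propanal F1. Cross-metathesis of F1 with excess 2-methyl-2-butene (second-generation Grubbs catalyst, CH2Cl2, 40 °C) comes back to the route at 4.

## Further compounds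

F1 | step 2 | 3-[3-hydroxy-4-(prop-2-en-1-yl)phenyl]propanal | O=CCCc1ccc(CC=C)c(O)c1
F2 | step 5 | (2R,3R)-2-{[4-(3-methylbut-2-en-1-yl)-3-(triisopropylsilyloxy)phenyl]methyl}-4-nitro-3-[4-(triisopropylsilyloxy)phenyl]butanal | O=C[C@H](Cc1ccc(CC=C(C)C)c(O[Si](C(C)C)(C(C)C)C(C)C)c1)[C@@H](C[N+](=O)[O-])c1ccc(O[Si](C(C)C)(C(C)C)C(C)C)cc1
F3 | step 5 | (2R,3R)-2-{[4-(3-methylbut-2-en-1-yl)-3-(triisopropylsilyloxy)phenyl]methyl}-4-nitro-3-[4-(triisopropylsilyloxy)phenyl]butanoic acid | OC(=O)[C@H](Cc1ccc(CC=C(C)C)c(O[Si](C(C)C)(C(C)C)C(C)C)c1)[C@@H](C[N+](=O)[O-])c1ccc(O[Si](C(C)C)(C(C)C)C(C)C)cc1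
F4 | step 6 | 3-[4-bromo-3-(triisopropylsilyloxy)phenyl]propanal | O=CCCc1ccc(Br)c(O[Si](C(C)C)(C(C)C)C(C)C)c1
F5 | step 6 | (4R,5R)-5-{[4-bromo-3-(triisopropylsilyloxy)phenyl]methyl}-4-[4-(triisopropylsilyloxy)phenyl]-4,5-dihydro-6H-1,2-oxazin-6-one 2-oxide | O=C1O[N+]([O-])=C[C@@H](c2ccc(O[Si](C(C)C)(C(C)C)C(C)C)cc2)[C@H]1Cc1ccc(Br)c(O[Si](C(C)C)(C(C)C)C(C)C)c1
F6 | step 6 | methyl (2R,3R)-2-{[4-bromo-3-(triisopropylsilyloxy)phenyl]methyl}-4-nitro-3-[4-(triisopropylsilyloxy)phenyl]butanoate | COC(=O)[C@H](Cc1ccc(Br)c(O[Si](C(C)C)(C(C)C)C(C)C)c1)[C@@H](C[N+](=O)[O-])c1ccc(O[Si](C(C)C)(C(C)C)C(C)C)cc1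
F7 | step 6 | (2R,3R)-3-{[4-bromo-3-(triisopropylsilyloxy)phenyl]methyl}-4-methoxy-4-oxo-2-[4-(triisopropylsilyloxy)phenyl]butanoic acid | COC(=O)[C@H](Cc1ccc(Br)c(O[Si](C(C)C)(C(C)C)C(C)C)c1)[C@@H](C(=O)O)c1ccc(O[Si](C(C)C)(C(C)C)C(C)C)cc1
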